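Assumption: the chain is numbered C1 (carboxyl carbon) to C19 (terminal methyl) along the backbone of the SMILES. The target is then (3R,6S,7S,12S,14R,15R,16R,17R,18R), and acid 1 is taken as the enantiopure commercial material.

## Analysis of the target

The target is a linear C19 polyketide acid. One part of the chain is closed to an oxane ring (O, C3, C4, C5, C6, C7). The rest carries an (8E,10E)-diene, a tertiary allylic carbinol at C12, a trisubstituted oxirane (C14, C15, O) and the C16 methyl / C17 methoxy / C18 hydroxy triad.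

There are nine stereocentres. On the oxane all three substituents are equatorial (C3/C7 cis, C6/C7 trans). C16, C17 and C18 are all syn in the zigzag chain. On the oxirane, C13 and C16 are trans, so the oxirane derives from an (E)-C14=C15 alkene.

C12 is the hard centre. It is quaternary (OH, CH3, C11, C13), has no neighbouring stereocentre, and lies 1,3 to C14 and 1,5 to C16 across what will be a planar alkene. Neither chelation nor Felkin control reaches it, and a chiral reagent would have to tell a methyl group from a methylene group.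

The feature the route exploits is the C11–C15 segment. C12 is tied through the C13 methylene to C14, so C11–C12(O)–C13–C14=C15 in the alkene precursor is a γ,δ-unsaturated α-oxygenated carbonyl array. That is the product pattern of a [3,3] shift in which C15 serves as a disposable allylic carbinol.

The sensitive groups are these. The C12 dienylic tertiary alcohol ionises with acid. The oxirane can be opened by the C18 hydroxyl (5-exo) or by acid. The diene forbids hydrogenolysis and unselective epoxidation. A free C12 hydroxyl is allylic to C10=C11 and homoallylic to C14=C15, so it would misdirect a metal-catalysed epoxidation. The order of the late steps is therefore as important as the bond constructions.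

## Retrosynthetic reasoning

**32 back to 29.** The last operations remove only the C12 silyl ether and the methyl ester (32 from 30 through 31). The oxirane C–O bonds are cut next (30 from 29). Epoxidation is placed after the diene is built because the free C18 hydroxyl of 29 can deliver oxygen to C14=C15 alone, while the C12 oxygen is silylated and cannot direct attack on C10=C11. This step sets C14 and C15 together from C18.

**29 and 28 back to 17 and 27.** The C9–C10 bond, an sp2–sp2 bond in the middle of the diene, is cut. It divides the molecule into the oxane half 27 (C1–C9) and the chain half 17 (C10–C19). The forward reaction is a Suzuki coupling that keeps both alkene geometries.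

**17 back to 13.** C10 is a one-carbon homologation of aldehyde 16 (C11). The benzyl groups are exchanged for silyl groups at triol 14 and tris-silyl ether 15, where the only π system is one isolated alkene, so a dissolving-metal debenzylation is safe.

**13 back to 10 (key disconnection).** The C12–C13 bond is cut. Alcohol 13 arises through silyl ester 12 and ketene acetal 11 from allyl ester 10 by an Ireland–Claisen rearrangement. This cut is preferred over C11–C12 because it turns the isolated quaternary carbinol into an enolate carbon. The facial choice at that carbon is dictated by the C15 carbinol through a chair transition state, and the same event creates the (E)-C14=C15 alkene needed for the oxirane. The precursor 10 has no quaternary centre and is simply the ester of a secondary allylic alcohol with acid 1.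

**10 back to 1, 3 and 4.** Ester 10 comes from diol 8 by acylation at O15 (giving 9) and methylation at O17. Diol 8 comes from aldol adduct 6 by a 1,3-syn reduction that sets C17. Adduct 6 comes from ketone 3 and methacrolein 4 by cutting C15–C16, an aldol reaction in which the C18 benzyloxy group sets C16 and C15 in one event. Ketone 3 comes from acid 1 through amide 2. Acid 1 thus supplies C17–C19 and, a second time, C11–C12 with its methyl group. Every stereocentre of the C10–C19 half is relayed from the one purchased centre, C18.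

**27 back to 18 and 21.** The C8 methyl and the C9 iodide come from carbometalation of alkyne 25. The oxane C3–O bond is cut to hydroxy enoate 23, closed forward by an oxa-Michael addition that sets C3 under thermodynamic control. The C3–C4 bond is cut to alkene 20 and iodoacrylate 21. Alcohol 20 comes from ynal 18 by an anti-crotylboration that sets C6 and C7 together.

## Alternatives that were turned down

Alternative 1: the textbook route. The C9–C10 coupling is kept, but C12 is made by forming the C11–C12 bond, adding an alkynyl or alkenyl metal to methyl ketone A1 to give carbinol A2. It was turned down because the carbonyl of A1 is flanked by a methyl and a methylene group of nearly equal size, and the nearest stereocentre, C16, is 1,5 across the planar C14=C15 alkene. Neither the substrate nor a chiral reagent can distinguish the faces, so A2 would form as a mixture of C12 epimers that has to be separated late. A1 is also a β,γ-unsaturated ketone that drifts into conjugation under basic organometallic conditions. The route is a few steps shorter on paper but leaves the hardest centre unsolved.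

Alternative 2: a cyclic template. The C12–C13 bond is made by alkylating the enolate of the chiral dioxolanone template A3 (a cyclic acetal that stores the configuration of an α-hydroxy acid) with allylic bromide A4 to give A5. The acetal centre would set C12 reliably. It was turned down as the main route for step economy and reach. The template sets one stereocentre only, and A4 needs the (E)-C14=C15 alkene from a separate olefination of an epimerisable α-methyl aldehyde, then a reduction and a bromination, about four steps more than the ester 10 costs. The SN2 alkylation of a fully substituted enolate by a β-branched allylic bromide also competes with SN2′ attack and elimination. The idea is kept as a fallback.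

Alternative 3: an enzymatic key step. The C12–H bond of the 12-deoxy acid A6 is hydroxylated late by a cytochrome P450 monooxygenase. It was turned down on structural grounds. Such hydroxylations proceed with retention, so A6 must carry its C12 hydrogen exactly where the target has the hydroxyl, which fixes A6 as the (12R)-methyl compound. A6 would then itself need a full synthesis of the same length as the present one. The enzyme would also have to select the tertiary allylic C12–H over the allylic, ether-activated C7–H, the tertiary C6–H and C16–H, and the diene and oxirane. No enzyme is known to do this on this skeleton, so the risk could not be confined to one step with a chemical fallback.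

Key step: step 7

## Route

Step 1
Reactants: 1 (2R)-2-(benzyloxy)propanoic acid
Product: 2 (2R)-2-(benzyloxy)-N-methoxy-N-methylpropanamide
Conditions: MeNHOMe·HCl, EDC·HCl, HOBt (cat.), N-methylmorpholine, CH2Cl2, 0 → 23 °C
Reagents that add atoms: N,O-dimethylhydroxylamine hydrochloride, CNOC.Cl
Why: Carbodiimide amidation to the Weinreb amide; the buffered, HOBt-mediated activation should leave the α-benzyloxy stereocentre (the future C18) untouched.

Step 2
Reactants: 2 (2R)-2-(benzyloxy)-N-methoxy-N-methylpropanamide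
Product: 3 (2R)-2-(benzyloxy)pentan-3-one
Conditions: EtMgBr, THF, 0 °C; aq. NH4Cl
Reagents that add atoms: ethylmagnesium bromide, CC[Mg]Br
Why: Weinreb ketone synthesis; the chelated magnesium adduct stops over-addition, and the ketone is released only on work-up, so C18 is not exposed to base.

Step 3
Reactants: 3 (2R)-2-(benzyloxy)pentan-3-one; 4 2-methylprop-2-enal (methacrolein)
Product: 6 (2R,4S,5S)-2-(benzyloxy)-5-hydroxy-4,6-dimethylhept-6-en-3-one, via trichlorotitanium enolate 5 (not isolated)
Conditions: TiCl4, i-Pr2NEt, CH2Cl2, −78 °C; then 4, −78 °C; aq. NH4Cl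
Reagents that add atoms: none
Why: Titanium-mediated aldol reaction of an α-benzyloxy ethyl ketone: the chair transition state of the (Z)-enolate 5 should give the 2,4-syn-4,5-syn adduct, the course established for this ketone class with enals; C16 and C15 are thus set in one event by C18.

Step 4
Reactants: 6 (2R,4S,5S)-2-(benzyloxy)-5-hydroxy-4,6-dimethylhept-6-en-3-one
Product: 8 (2R,3R,4S,5S)-2-(benzyloxy)-4,6-dimethylhept-6-ene-3,5-diol, via diethylboron aldolate 7 (not isolated)
Conditions: Et2BOMe, THF/MeOH (4:1), −78 °C; NaBH4; then MeOH (co-evaporation)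
Reagents that add atoms: none
Why: Narasaka–Prasad reduction: external hydride attacks the six-membered boron chelate 7 axially and should give the 1,3-syn diol, which sets C17 syn to C15 and hence syn to C16 and C18.

Step 5
Reactants: 8 (2R,3R,4S,5S)-2-(benzyloxy)-4,6-dimethylhept-6-ene-3,5-diol; 1 (2R)-2-(benzyloxy)propanoic acid
Product: 9 (3S,4R,5R,6R)-6-(benzyloxy)-5-hydroxy-2,4-dimethylhept-1-en-3-yl (2R)-2-(benzyloxy)propanoate
Conditions: 1 (1.05 equiv), DIC, DMAP (0.1 equiv), CH2Cl2, −30 → 0 °C
Reagents that add atoms: none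
Why: Steglich esterification under kinetic control; the allylic C15 hydroxyl, next to the flat isopropenyl group, should be acylated faster than the C17 hydroxyl, which sits between two branched stereocentres. The configuration of the acyl α-carbon does not matter, because step 7 erases it.

Step 6
Reactants: 9 (3S,4R,5R,6R)-6-(benzyloxy)-5-hydroxy-2,4-dimethylhept-1-en-3-yl (2R)-2-(benzyloxy)propanoate
Product: 10 (3S,4S,5R,6R)-6-(benzyloxy)-5-methoxy-2,4-dimethylhept-1-en-3-yl (2R)-2-(benzyloxy)propanoate
Conditions: Me3OBF4, 1,8-bis(dimethylamino)naphthalene, CH2Cl2, 0 → 23 °C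
Reagents that add atoms: trimethyloxonium tetrafluoroborate, C[O+](C)C.F[B-](F)(F)F
Why: O-methylation with a Meerwein salt and a non-nucleophilic proton scavenger; no alkoxide is formed, so 1,3-acyl migration and elimination should not occur.

Step 7
Reactants: 10 (3S,4S,5R,6R)-6-(benzyloxy)-5-methoxy-2,4-dimethylhept-1-en-3-yl (2R)-2-(benzyloxy)propanoate
Product: 13 (2S,4E,6S,7R,8R)-2,8-bis(benzyloxy)-7-methoxy-2,4,6-trimethylnon-4-en-1-ol, via silyl ketene acetal 11 (not isolated), via trimethylsilyl ester 12 (not isolated)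
Conditions: LiN(iPr)2, THF, −78 °C; TMSCl, Et3N, −78 → 23 °C, then 60 °C; LiAlH4, 0 °C; aq. KNaC4H4O6
Reagents that add atoms: none
Why: LiN(iPr)2 removes the only acidic hydrogen of 10, the lactate α-hydrogen, and the lithium enolate is held in the (Z) geometry by chelation of lithium between the enolate oxygen and the α-benzyloxy oxygen; silylation freezes this geometry in 11. Warming triggers the Ireland–Claisen [3,3]-sigmatropic rearrangement, whose closest precedent is the rearrangement of allyl esters of O-protected lactic and glycolic acids through chelated enolates. No ring of the product is closed: the six-membered array O–C11–C12···C13–C14–C15 exists only as a chair transition state. In that chair the C16 branch on C15 lies pseudo-equatorial, which gives the (E)-C14=C15 alkene, and the enolate geometry places the C12 methyl pseudo-axial and the benzyloxy group pseudo-equatorial. The new C12–C13 bond therefore forms on one face of C12 only, so the (15S) carbinol, which is destroyed, is traded for the (12S) quaternary centre. The selectivities needed are the enolate geometry, secured by the chelating α-benzyloxy group, and chair over boat, secured by the acyclic ester and the unhindered C13 methylene terminus. C16, C17 and C18 carry no acidic hydrogen and should pass unchanged. LiAlH4 then reduces silyl ester 12 in the same flask, so the α-alkoxy acid is never handled.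

Step 8
Reactants: 13 (2S,4E,6S,7R,8R)-2,8-bis(benzyloxy)-7-methoxy-2,4,6-trimethylnon-4-en-1-ol
Product: 14 (2S,4E,6S,7R,8R)-7-methoxy-2,4,6-trimethylnon-4-ene-1,2,8-triol
Conditions: Na, NH3 (l), THF, −78 °C; NH4Cl
Reagents that add atoms: none
Why: Dissolving-metal (Birch-type) debenzylation; the isolated trisubstituted alkene, the methyl ether and the alkoxides are inert, and no C–O bond of 13 is allylic, so only the two benzyl ethers should be cleaved.

Step 9
Reactants: 14 (2S,4E,6S,7R,8R)-7-methoxy-2,4,6-trimethylnon-4-ene-1,2,8-triol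
Product: 15 (2S,4E,6S,7R,8R)-7-methoxy-2,4,6-trimethyl-1,2,8-tris[(triethylsilyl)oxy]non-4-ene
Conditions: TESOTf, 2,6-lutidine, CH2Cl2, −78 → 0 °C
Reagents that add atoms: triethylsilyl trifluoromethanesulfonate, CC[Si](CC)(CC)OS(=O)(=O)C(F)(F)F
Why: Silylation with a silyl triflate, which is reactive enough for the tertiary C12 hydroxyl; the C12 ether is the group that later blocks direction of the epoxidation from C12.

Step 10
Reactants: 15 (2S,4E,6S,7R,8R)-7-methoxy-2,4,6-trimethyl-1,2,8-tris[(triethylsilyl)oxy]non-4-ene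
Product: 16 (2S,4E,6S,7R,8R)-7-methoxy-2,4,6-trimethyl-2,8-bis[(triethylsilyl)oxy]non-4-enal
Conditions: (COCl)2, DMSO, CH2Cl2, −78 → −30 °C; Et3N, −78 → 0 °C
Reagents that add atoms: none
Why: Swern oxidation with direct cleavage–oxidation of the primary triethylsilyl ether; the secondary and tertiary silyl ethers are too hindered to react, and the aldehyde has no α-hydrogen to epimerise.

Step 11
Reactants: 16 (2S,4E,6S,7R,8R)-7-methoxy-2,4,6-trimethyl-2,8-bis[(triethylsilyl)oxy]non-4-enal
Product: 17 2-[(1E,3S,5E,7S,8R,9R)-8-methoxy-3,5,7-trimethyl-3,9-bis[(triethylsilyl)oxy]deca-1,5-dien-1-yl]-4,4,5,5-tetramethyl-1,3,2-dioxaborolane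
Conditions: CrCl2, Cl2CHBpin, LiI, THF, 23 °C
Reagents that add atoms: 2-(dichloromethyl)-4,4,5,5-tetramethyl-1,3,2-dioxaborolane, ClC(Cl)B1OC(C)(C)C(C)(C)O1
Why: Takai–Utimoto chromium-mediated boryl-olefination, which should give the (E)-alkenylboronate (C10=C11); a non-enolisable aldehyde is a good substrate.

Step 12
Reactants: 18 3-(trimethylsilyl)prop-2-ynal
Product: 20 (3S,4S)-4-methyl-1-(trimethylsilyl)hex-5-en-1-yn-3-ol, via borinate 19 (not isolated)
Conditions: trans-2-butene, KOtBu, n-BuLi, THF, −78 → −45 °C; (−)-Ipc2BOMe, −78 °C; BF3·OEt2; 18, −78 °C; NaOH, H2O2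
Reagents that add atoms: trans-but-2-ene, C/C=C/C
Why: Brown asymmetric crotylboration through a chair transition state: the (E)-crotyl group gives the anti relation of C6 and C7, and the isopinocampheyl groups derived from (+)-α-pinene should select the aldehyde face that leads to the (3S,4S) alcohol.

Step 13
Reactants: 20 (3S,4S)-4-methyl-1-(trimethylsilyl)hex-5-en-1-yn-3-ol; 21 methyl (2E)-3-iodoprop-2-enoate
Product: 23 methyl (2E,6S,7S)-7-hydroxy-6-methyl-9-(trimethylsilyl)non-2-en-8-ynoate, via alkylborane 22 (not isolated)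
Conditions: 9-BBN (2.2 equiv), THF, 0 → 23 °C; then 21, Pd(dppf)Cl2, AsPh3, Cs2CO3, DMF/H2O, 23 °C
Reagents that add atoms: none
Why: Anti-Markovnikov hydroboration of the terminal alkene (the silylated alkyne reacts much more slowly), then B-alkyl Suzuki–Miyaura coupling with the β-iodoacrylate to form C3–C4; the geometry of the enoate is not critical, because it is lost in step 14.

Step 14
Reactants: 23 methyl (2E,6S,7S)-7-hydroxy-6-methyl-9-(trimethylsilyl)non-2-en-8-ynoate
Product: 25 methyl 2-[(2R,5S,6S)-6-ethynyl-5-methyloxan-2-yl]acetate, via silylalkynyl oxane 24 (not isolated)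
Conditions: KOtBu (0.3 equiv), THF, 0 → 23 °C; then MeOH, K2CO3, 23 °C
Reagents that add atoms: none
Why: Intramolecular oxa-Michael addition (6-exo-trig) under equilibrating conditions should give the all-equatorial 2,6-cis oxane, which sets C3; methanolysis then removes the alkynyl silyl group without transesterifying the methyl ester.

Step 15
Reactants: 25 methyl 2-[(2R,5S,6S)-6-ethynyl-5-methyloxan-2-yl]acetate
Product: 27 methyl 2-[(2R,5S,6S)-6-[(1E)-1-iodoprop-1-en-2-yl]-5-methyloxan-2-yl]acetate, via alkenylalane 26 (not isolated)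
Conditions: Me3Al, Cp2ZrCl2 (0.25 equiv), H2O (1 equiv), CH2Cl2, −20 °C; I2, THF, −20 → 0 °C
Reagents that add atoms: trimethylaluminium, C[Al](C)C; iodine, II
Why: Negishi zirconium-catalysed carboalumination (syn addition, methyl to the internal carbon C8) and iodinolysis with retention give the (E)-iodide; the water-accelerated variant at low temperature should be faster than attack on the ester.

Step 16
Reactants: 17 2-[(1E,3S,5E,7S,8R,9R)-8-methoxy-3,5,7-trimethyl-3,9-bis[(triethylsilyl)oxy]deca-1,5-dien-1-yl]-4,4,5,5-tetramethyl-1,3,2-dioxaborolane; 27 methyl 2-[(2R,5S,6S)-6-[(1E)-1-iodoprop-1-en-2-yl]-5-methyloxan-2-yl]acetate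
Product: 28 methyl 2-[(2R,5S,6S)-6-[(2E,4E,6S,8E,10S,11R,12R)-11-methoxy-6,8,10-trimethyl-6,12-bis[(triethylsilyl)oxy]trideca-2,4,8-trien-2-yl]-5-methyloxan-2-yl]acetate
Conditions: Pd(PPh3)4, Cs2CO3, THF/H2O, 55 °C
Reagents that add atoms: none
Why: Suzuki–Miyaura coupling of an alkenyl iodide with an alkenylboronate forms C9–C10 with retention of both geometries and gives the (8E,10E)-diene.

Step 17
Reactants: 28 methyl 2-[(2R,5S,6S)-6-[(2E,4E,6S,8E,10S,11R,12R)-11-methoxy-6,8,10-trimethyl-6,12-bis[(triethylsilyl)oxy]trideca-2,4,8-trien-2-yl]-5-methyloxan-2-yl]acetate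
Product: 29 methyl 2-[(2R,5S,6S)-6-[(2E,4E,6S,8E,10S,11R,12R)-12-hydroxy-11-methoxy-6,8,10-trimethyl-6-[(triethylsilyl)oxy]trideca-2,4,8-trien-2-yl]-5-methyloxan-2-yl]acetate
Conditions: HF·pyridine, pyridine, THF, 0 °C
Reagents that add atoms: none
Why: Sterically controlled desilylation with buffered fluoride: the secondary C18 triethylsilyl ether should be cleaved much faster than the tertiary one at C12, and the buffered medium should not ionise the dienylic C12–O bond.

Step 18
Reactants: 29 methyl 2-[(2R,5S,6S)-6-[(2E,4E,6S,8E,10S,11R,12R)-12-hydroxy-11-methoxy-6,8,10-trimethyl-6-[(triethylsilyl)oxy]trideca-2,4,8-trien-2-yl]-5-methyloxan-2-yl]acetate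
Product: 30 methyl 2-[(2R,5S,6S)-6-[(2E,4E,6S)-7-[(2R,3R)-3-[(2R,3R,4R)-4-hydroxy-3-methoxypentan-2-yl]-2-methyloxiran-2-yl]-6-methyl-6-[(triethylsilyl)oxy]hepta-2,4-dien-2-yl]-5-methyloxan-2-yl]acetate
Conditions: VO(acac)2 (5 mol %), t-BuOOH, CH2Cl2, −15 °C
Reagents that add atoms: tert-butyl hydroperoxide, CC(C)(C)OO
Why: Hydroxyl-directed vanadium-catalysed epoxidation: the C18 alkoxide binds vanadium and delivers oxygen to the bishomoallylic C14=C15 alkene in a conformation fixed by allylic strain at C16, which should give the (14R,15R) oxirane; the diene has no free hydroxyl nearby, because O12 is silylated.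

Step 19
Reactants: 30 methyl 2-[(2R,5S,6S)-6-[(2E,4E,6S)-7-[(2R,3R)-3-[(2R,3R,4R)-4-hydroxy-3-methoxypentan-2-yl]-2-methyloxiran-2-yl]-6-methyl-6-[(triethylsilyl)oxy]hepta-2,4-dien-2-yl]-5-methyloxan-2-yl]acetate
Product: 32 2-[(2R,5S,6S)-6-[(2E,4E,6S)-6-hydroxy-7-[(2R,3R)-3-[(2R,3R,4R)-4-hydroxy-3-methoxypentan-2-yl]-2-methyloxiran-2-yl]-6-methylhepta-2,4-dien-2-yl]-5-methyloxan-2-yl]acetic acid, via methyl ester 31 (not isolated)
Conditions: TBAF, AcOH, THF, 23 °C; then LiOH, THF/MeOH/H2O, 0 → 23 °C; 0.1 M HCl to pH 4.5 at 0 °C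
Reagents that add atoms: lithium hydroxide, [Li+].[OH-]
Why: Buffered fluoride removes the tertiary silyl ether without generating a free alkoxide near the oxirane, and saponification under mild aqueous conditions releases the acid; no acidic step stronger than pH 4.5 touches the oxirane or the dienylic alcohol.

## Compound list

1 | (2R)-2-(benzyloxy)propanoic acid | C[C@@H](OCc1ccccc1)C(=O)O | starting material
2 | (2R)-2-(benzyloxy)-N-methoxy-N-methylpropanamide | C[C@@H](OCc1ccccc1)C(=O)N(C)OC | intermediate
3 | (2R)-2-(benzyloxy)pentan-3-one | CCC(=O)[C@@H](C)OCc1ccccc1 | intermediate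
4 | 2-methylprop-2-enal (methacrolein) | CC(=C)C=O | starting material
5 | trichlorotitanium (Z)-enolate of 3 (not isolated) | C/C=C(\O[Ti](Cl)(Cl)Cl)[C@@H](C)OCc1ccccc1 | intermediate
6 | (2R,4S,5S)-2-(benzyloxy)-5-hydroxy-4,6-dimethylhept-6-en-3-one | O=C([C@@H](C)[C@H](O)C(C)=C)[C@@H](C)OCc1ccccc1 | intermediate
7 | diethylboron aldolate of 6 (not isolated) | O=C([C@@H](C)[C@H](OB(CC)CC)C(C)=C)[C@@H](C)OCc1ccccc1 | intermediate
8 | (2R,3R,4S,5S)-2-(benzyloxy)-4,6-dimethylhept-6-ene-3,5-diol | O[C@H]([C@@H](C)[C@H](O)C(C)=C)[C@@H](C)OCc1ccccc1 | intermediate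
9 | (3S,4R,5R,6R)-6-(benzyloxy)-5-hydroxy-2,4-dimethylhept-1-en-3-yl (2R)-2-(benzyloxy)propanoate | O[C@H]([C@@H](C)[C@H](OC(=O)[C@@H](C)OCc1ccccc1)C(C)=C)[C@@H](C)OCc1ccccc1 | intermediate
10 | (3S,4S,5R,6R)-6-(benzyloxy)-5-methoxy-2,4-dimethylhept-1-en-3-yl (2R)-2-(benzyloxy)propanoate | CO[C@H]([C@@H](C)[C@H](OC(=O)[C@@H](C)OCc1ccccc1)C(C)=C)[C@@H](C)OCc1ccccc1 | intermediate
11 | (Z)-O-trimethylsilyl ketene acetal of 10 (not isolated) | CO[C@H]([C@@H](C)[C@H](O/C(O[Si](C)(C)C)=C(\C)OCc1ccccc1)C(C)=C)[C@@H](C)OCc1ccccc1 | intermediate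
12 | trimethylsilyl (2S,4E,6S,7R,8R)-2,8-bis(benzyloxy)-7-methoxy-2,4,6-trimethylnon-4-enoate (not isolated) | CO[C@H]([C@@H](C)/C=C(\C)C[C@](C)(OCc1ccccc1)C(=O)O[Si](C)(C)C)[C@@H](C)OCc1ccccc1 | intermediate
13 | (2S,4E,6S,7R,8R)-2,8-bis(benzyloxy)-7-methoxy-2,4,6-trimethylnon-4-en-1-ol | CO[C@H]([C@@H](C)/C=C(\C)C[C@](C)(OCc1ccccc1)CO)[C@@H](C)OCc1ccccc1 | intermediate
14 | (2S,4E,6S,7R,8R)-7-methoxy-2,4,6-trimethylnon-4-ene-1,2,8-triol | CO[C@H]([C@@H](C)/C=C(\C)C[C@](C)(O)CO)[C@@H](C)O | intermediate
15 | (2S,4E,6S,7R,8R)-7-methoxy-2,4,6-trimethyl-1,2,8-tris[(triethylsilyl)oxy]non-4-ene | CO[C@H]([C@@H](C)/C=C(\C)C[C@](C)(O[Si](CC)(CC)CC)CO[Si](CC)(CC)CC)[C@@H](C)O[Si](CC)(CC)CC | intermediate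
16 | (2S,4E,6S,7R,8R)-7-methoxy-2,4,6-trimethyl-2,8-bis[(triethylsilyl)oxy]non-4-enal | CO[C@H]([C@@H](C)/C=C(\C)C[C@](C)(O[Si](CC)(CC)CC)C=O)[C@@H](C)O[Si](CC)(CC)CC | intermediate
17 | 2-[(1E,3S,5E,7S,8R,9R)-8-methoxy-3,5,7-trimethyl-3,9-bis[(triethylsilyl)oxy]deca-1,5-dien-1-yl]-4,4,5,5-tetramethyl-1,3,2-dioxaborolane | CO[C@H]([C@@H](C)/C=C(\C)C[C@](C)(O[Si](CC)(CC)CC)/C=C/B1OC(C)(C)C(C)(C)O1)[C@@H](C)O[Si](CC)(CC)CC | intermediate
18 | 3-(trimethylsilyl)prop-2-ynal | C[Si](C)(C)C#CC=O | starting material
19 | diisopinocampheylborinate of 20 (not isolated) | C[Si](C)(C)C#C[C@@H](OB([C@@H]1C[C@@H]2C[C@H]([C@H]1C)C2(C)C)[C@@H]1C[C@@H]2C[C@H]([C@H]1C)C2(C)C)[C@@H](C)C=C | intermediate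
20 | (3S,4S)-4-methyl-1-(trimethylsilyl)hex-5-en-1-yn-3-ol | C[Si](C)(C)C#C[C@@H](O)[C@@H](C)C=C | intermediate
21 | methyl (2E)-3-iodoprop-2-enoate | COC(=O)/C=C/I | starting material
22 | 9-borabicyclo[3.3.1]nonane adduct of 20, boron on C4 and on the hydroxyl oxygen (not isolated) | C[Si](C)(C)C#C[C@@H](OB1C2CCCC1CCC2)[C@@H](C)CCB1C2CCCC1CCC2 | intermediate
23 | methyl (2E,6S,7S)-7-hydroxy-6-methyl-9-(trimethylsilyl)non-2-en-8-ynoate | C[Si](C)(C)C#C[C@@H](O)[C@@H](C)CC/C=C/C(=O)OC | intermediate
24 | methyl 2-[(2R,5S,6S)-5-methyl-6-[(trimethylsilyl)ethynyl]oxan-2-yl]acetate (not isolated) | C[Si](C)(C)C#C[C@H]1O[C@@H](CC(=O)OC)CC[C@@H]1C | intermediate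
25 | methyl 2-[(2R,5S,6S)-6-ethynyl-5-methyloxan-2-yl]acetate | C#C[C@H]1O[C@@H](CC(=O)OC)CC[C@@H]1C | intermediate
26 | methyl 2-[(2R,5S,6S)-6-[(1E)-1-(dimethylalumanyl)prop-1-en-2-yl]-5-methyloxan-2-yl]acetate (not isolated) | C[Al](C)/C=C(\C)[C@H]1O[C@@H](CC(=O)OC)CC[C@@H]1C | intermediate
27 | methyl 2-[(2R,5S,6S)-6-[(1E)-1-iodoprop-1-en-2-yl]-5-methyloxan-2-yl]acetate | I/C=C(\C)[C@H]1O[C@@H](CC(=O)OC)CC[C@@H]1C | intermediate
28 | methyl 2-[(2R,5S,6S)-6-[(2E,4E,6S,8E,10S,11R,12R)-11-methoxy-6,8,10-trimethyl-6,12-bis[(triethylsilyl)oxy]trideca-2,4,8-trien-2-yl]-5-methyloxan-2-yl]acetate | CO[C@H]([C@@H](C)/C=C(\C)C[C@](C)(O[Si](CC)(CC)CC)/C=C/C=C(\C)[C@H]1O[C@@H](CC(=O)OC)CC[C@@H]1C)[C@@H](C)O[Si](CC)(CC)CC | intermediate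
29 | methyl 2-[(2R,5S,6S)-6-[(2E,4E,6S,8E,10S,11R,12R)-12-hydroxy-11-methoxy-6,8,10-trimethyl-6-[(triethylsilyl)oxy]trideca-2,4,8-trien-2-yl]-5-methyloxan-2-yl]acetate | CO[C@H]([C@@H](C)/C=C(\C)C[C@](C)(O[Si](CC)(CC)CC)/C=C/C=C(\C)[C@H]1O[C@@H](CC(=O)OC)CC[C@@H]1C)[C@@H](C)O | intermediate
30 | methyl 2-[(2R,5S,6S)-6-[(2E,4E,6S)-7-[(2R,3R)-3-[(2R,3R,4R)-4-hydroxy-3-methoxypentan-2-yl]-2-methyloxiran-2-yl]-6-methyl-6-[(triethylsilyl)oxy]hepta-2,4-dien-2-yl]-5-methyloxan-2-yl]acetate | CO[C@H]([C@@H](C)[C@H]1O[C@]1(C)C[C@](C)(O[Si](CC)(CC)CC)/C=C/C=C(\C)[C@H]1O[C@@H](CC(=O)OC)CC[C@@H]1C)[C@@H](C)O | intermediate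
31 | methyl 2-[(2R,5S,6S)-6-[(2E,4E,6S)-6-hydroxy-7-[(2R,3R)-3-[(2R,3R,4R)-4-hydroxy-3-methoxypentan-2-yl]-2-methyloxiran-2-yl]-6-methylhepta-2,4-dien-2-yl]-5-methyloxan-2-yl]acetate (not isolated) | CO[C@H]([C@@H](C)[C@H]1O[C@]1(C)C[C@](C)(O)/C=C/C=C(\C)[C@H]1O[C@@H](CC(=O)OC)CC[C@@H]1C)[C@@H](C)O | intermediate
32 | 2-[(2R,5S,6S)-6-[(2E,4E,6S)-6-hydroxy-7-[(2R,3R)-3-[(2R,3R,4R)-4-hydroxy-3-methoxypentan-2-yl]-2-methyloxiran-2-yl]-6-methylhepta-2,4-dien-2-yl]-5-methyloxan-2-yl]acetic acid | CO[C@H]([C@@H](C)[C@H]1O[C@]1(C)C[C@](C)(O)/C=C/C=C(\C)[C@H]1O[C@@H](CC(=O)O)CC[C@@H]1C)[C@@H](C)O | target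

## Step count and least certain steps

Total: 19 steps. Longest linear sequence: 15 steps (steps 1–11 and 16–19). The oxane branch is steps 12–15.

**Step 7 (key step).** The most likely failure is incomplete chelation control during enolisation, which gives a mixed enolate geometry and erodes the transfer of configuration from C15 to C12. A second failure is fragmentation of the lithium enolate to a ketene and the C15 alkoxide before silylation. Fallback (template control in place of chirality transfer): it sets out from 10 and returns at 14. Methanolysis (K2CO3, MeOH) cleaves the lactate ester to allylic alcohol F1. SOCl2 in Et2O transposes it (SNi′ through a cyclic transition state) to the primary (E)-allylic chloride F2. The lithium enolate of dioxolanone F3, prepared from (R)-lactic acid and pivalaldehyde, is alkylated by F2 in the presence of LiI on the face away from the tert-butyl group, which gives alkylated dioxolanone F4 with C12 set by the acetal centre. LiAlH4 opens F4 to diol F5, and Na in NH3 removes the remaining benzyl group to give triol 14.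

**Step 5.** The risk is acylation at the C17 hydroxyl or at both hydroxyls, and 1,3-acyl migration under the basic catalyst, because the two secondary hydroxyls differ only in their steric surroundings. Fallback (differentiation by functional-group type instead of sterics): it sets out from 8 and returns at 10. MnO2 oxidises only the allylic C15 hydroxyl to give hydroxy enone F6. Me3OBF4 with 1,8-bis(dimethylamino)naphthalene methylates the single remaining hydroxyl to give methoxy enone F7. Zn(BH4)2 reduces the enone through a chelate with the C17 methoxy group, with hydride anti to the C16 methyl, and should restore the (15S) allylic alcohol F8. Esterification of F8 with 1 (DIC, DMAP) gives 10 without any regiochemical question.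

**Step 18.** The risks are poor facial selectivity, if the bulky silyl ether at C12 distorts the conformation about C13–C14, competing oxidation of the diene on long reaction times, and opening of the new oxirane by the C18 hydroxyl. Fallback (reagent-controlled epoxidation before the diene exists): it sets out from 15 and returns at 30. Shi epoxidation of 15, its only alkene, with the D-fructose-derived ketone catalyst and KHSO5 gives epoxide F9. The Swern step gives epoxy aldehyde F10. CrCl2, Cl2CHBpin and LiI give epoxy alkenylboronate F11. Suzuki coupling with 27 gives the bis-silyl ether F12, and HF·pyridine frees the C18 hydroxyl to give 30.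

**Step 15.** The risk is attack of the organoaluminium reagent on the methyl ester, or stalling of the carbometalation through chelation of aluminium by the ring oxygen and the ester. Fallback (reversed coupling polarity without organoaluminium): it sets out from 25 and 16 and returns at 28. Copper-catalysed methylboration of 25 (CuCl, Xantphos, B2pin2, MeI, NaOtBu; syn addition, boron to the terminal carbon) gives alkenylboronate F13. Takai iodo-olefination of 16 (CHI3, CrCl2) gives alkenyl iodide F14. Suzuki coupling of F13 with F14 (Pd(PPh3)4, Cs2CO3) gives 28.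

## Further compounds

F1 | step 7 | (3S,4S,5R,6R)-6-(benzyloxy)-5-methoxy-2,4-dimethylhept-1-en-3-ol | CO[C@H]([C@@H](C)[C@H](O)C(C)=C)[C@@H](C)OCc1ccccc1
F2 | step 7 | (2E,4S,5R,6R)-6-(benzyloxy)-1-chloro-5-methoxy-2,4-dimethylhept-2-ene | CO[C@H]([C@@H](C)/C=C(\C)CCl)[C@@H](C)OCc1ccccc1
F3 | step 7 | (2R,5R)-2-tert-butyl-5-methyl-1,3-dioxolan-4-one | C[C@H]1O[C@@H](C(C)(C)C)OC1=O
F4 | step 7 | (2R,5S)-5-[(2E,4S,5R,6R)-6-(benzyloxy)-5-methoxy-2,4-dimethylhept-2-en-1-yl]-2-tert-butyl-5-methyl-1,3-dioxolan-4-one | CO[C@H]([C@@H](C)/C=C(\C)C[C@]1(C)O[C@@H](C(C)(C)C)OC1=O)[C@@H](C)OCc1ccccc1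
F5 | step 7 | (2S,4E,6S,7R,8R)-8-(benzyloxy)-7-methoxy-2,4,6-trimethylnon-4-ene-1,2-diol | CO[C@H]([C@@H](C)/C=C(\C)C[C@](C)(O)CO)[C@@H](C)OCc1ccccc1
F6 | step 5 | (4R,5R,6R)-6-(benzyloxy)-5-hydroxy-2,4-dimethylhept-1-en-3-one | O[C@H]([C@@H](C)C(=O)C(C)=C)[C@@H](C)OCc1ccccc1
F7 | step 5 | (4R,5R,6R)-6-(benzyloxy)-5-methoxy-2,4-dimethylhept-1-en-3-one | CO[C@H]([C@@H](C)C(=O)C(C)=C)[C@@H](C)OCc1ccccc1
F8 | step 5 | (3S,4S,5R,6R)-6-(benzyloxy)-5-methoxy-2,4-dimethylhept-1-en-3-ol | CO[C@H]([C@@H](C)[C@H](O)C(C)=C)[C@@H](C)OCc1ccccc1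
F9 | step 18 | (14R,15R)-epoxide of 15 (target numbering; 12S,16R,17R,18R unchanged) | CO[C@H]([C@@H](C)[C@H]1O[C@]1(C)C[C@](C)(O[Si](CC)(CC)CC)CO[Si](CC)(CC)CC)[C@@H](C)O[Si](CC)(CC)CC
F10 | step 18 | (14R,15R)-epoxide of aldehyde 16 (target numbering) | CO[C@H]([C@@H](C)[C@H]1O[C@]1(C)C[C@](C)(O[Si](CC)(CC)CC)C=O)[C@@H](C)O[Si](CC)(CC)CC
F11 | step 18 | (14R,15R)-epoxide of alkenylboronate 17 (target numbering) | CO[C@H]([C@@H](C)[C@H]1O[C@]1(C)C[C@](C)(O[Si](CC)(CC)CC)/C=C/B1OC(C)(C)C(C)(C)O1)[C@@H](C)O[Si](CC)(CC)CC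
F12 | step 18 | 12,18-bis(triethylsilyl) ether of methyl ester 31 | CO[C@H]([C@@H](C)[C@H]1O[C@]1(C)C[C@](C)(O[Si](CC)(CC)CC)/C=C/C=C(\C)[C@H]1O[C@@H](CC(=O)OC)CC[C@@H]1C)[C@@H](C)O[Si](CC)(CC)CC
F13 | step 15 | methyl 2-[(2R,5S,6S)-5-methyl-6-[(1E)-1-(4,4,5,5-tetramethyl-1,3,2-dioxaborolan-2-yl)prop-1-en-2-yl]oxan-2-yl]acetate | CC1(C)OB(/C=C(\C)[C@H]2O[C@@H](CC(=O)OC)CC[C@@H]2C)OC1(C)C
F14 | step 15 | (1E,3S,5E,7S,8R,9R)-1-iodo-8-methoxy-3,5,7-trimethyl-3,9-bis[(triethylsilyl)oxy]deca-1,5-diene | CO[C@H]([C@@H](C)/C=C(\C)C[C@](C)(O[Si](CC)(CC)CC)/C=C/I)[C@@H](C)O[Si](CC)(CC)CC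
A1 | alternative 1 | (4E,6S,7R,8R)-7-methoxy-4,6-dimethyl-8-[(triethylsilyl)oxy]non-4-en-2-one | CO[C@H]([C@@H](C)/C=C(\C)CC(C)=O)[C@@H](C)O[Si](CC)(CC)CC
A2 | alternative 1 | (5E,7S,8R,9R)-8-methoxy-3,5,7-trimethyl-9-[(triethylsilyl)oxy]dec-5-en-1-yn-3-ol, mixture of C3 epimers | CO[C@H]([C@@H](C)/C=C(\C)CC(C)(O)C#C)[C@@H](C)O[Si](CC)(CC)CC
A3 | alternative 2 | (2R,5R)-2-tert-butyl-5-methyl-1,3-dioxolan-4-one | C[C@H]1O[C@@H](C(C)(C)C)OC1=O
A4 | alternative 2 | (2E,4S,5R,6R)-1-bromo-5-methoxy-2,4-dimethyl-6-[(triethylsilyl)oxy]hept-2-ene | CO[C@H]([C@@H](C)/C=C(\C)CBr)[C@@H](C)O[Si](CC)(CC)CC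
A5 | alternative 2 | (2R,5S)-2-tert-butyl-5-[(2E,4S,5R,6R)-5-methoxy-2,4-dimethyl-6-[(triethylsilyl)oxy]hept-2-en-1-yl]-5-methyl-1,3-dioxolan-4-one | CO[C@H]([C@@H](C)/C=C(\C)C[C@]1(C)O[C@@H](C(C)(C)C)OC1=O)[C@@H](C)O[Si](CC)(CC)CC
A6 | alternative 3 | 2-[(2R,5S,6S)-6-[(2E,4E,6R)-7-[(2R,3R)-3-[(2R,3R,4R)-4-hydroxy-3-methoxypentan-2-yl]-2-methyloxiran-2-yl]-6-methylhepta-2,4-dien-2-yl]-5-methyloxan-2-yl]acetic acid | CO[C@H]([C@@H](C)[C@H]1O[C@]1(C)C[C@@H](C)/C=C/C=C(\C)[C@H]1O[C@@H](CC(=O)O)CC[C@@H]1C)[C@@H](C)O
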